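**Plan**
1. Retrosynthesis: the ten benzyl ethers come off last. The bond from the pyrogallol ring B to C-2 of the epigallocatechin ring C is cut next (key step), then the matching catechol ring B–C-2 bond of the epicatechin unit, and last the biaryl bond (Suzuki–Miyaura).
2. Enabling feature: both halves are the same (2R,3R)-5,7-dihydroxychroman-3-ol-2-yl unit, each with a free 3-OH cis to the aryl group on C-2. O-3 can carry an aryl borate that hands its ipso carbon to C-2 of the ring C oxocarbenium ion (stabilized by O-1) on its own face.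
3. Forward: one donor, (3R)-5,7-bis(benzyloxy)chroman-2,3-diol (rings A and C), is made from 3,5-bis(benzyloxy)phenol and methyl (R)-glycidate. A penta-O-benzyl bromo-iodo biaryl is made from two arenes. The first aryl transfer attaches ring C of the epicatechin unit, the second (key) that of the epigallocatechin unit; hydrogenolysis ends the route.
4. Stereochemistry: C-3 of both units comes from methyl (R)-glycidate (chiral pool). C-2 of both units is set by the O-3 boron tether (cis delivery). Helpers (MOM, halogens, boron, benzyl) are removed in steps 3, 9–13 and 14.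

Key step: step 13

Assumption: the target SMILES gives no descriptor for the biaryl axis, so the route fixes the four stereocentres and leaves the axis to substrate control; any persistent atropisomers would be separated at 28 or 29.

Step 1
Reactants: 1 3,5-bis(benzyloxy)phenol
Product: 2 1,3-bis(benzyloxy)-5-(methoxymethoxy)benzene
Conditions: MOMCl, i-Pr2NEt, CH2Cl2, 0 °C to rt
Reagents that add atoms: chloromethyl methyl ether, COCCl
Why: O-alkylation of the phenol gives the MOM ether, which is the strongest ortho-directing group for step 2 and is acid-labile beside benzyl ethers.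

Step 2
Reactants: 2 1,3-bis(benzyloxy)-5-(methoxymethoxy)benzene; 3 methyl (2R)-oxirane-2-carboxylate
Product: 6 methyl (2R)-3-[2,4-bis(benzyloxy)-6-(methoxymethoxy)phenyl]-2-hydroxypropanoate, via aryllithium 4 (not isolated), via arylmagnesium bromide 5 (not isolated)
Conditions: n-BuLi, THF, 0 °C; MgBr2·OEt2; CuI (10 mol %), 3, −40 to −10 °C; then 1 M HCl
Reagents that add atoms: none
Why: Directed ortho-metalation should occur between OMOM and OBn (cooperating directing groups), and the copper-catalysed Grignard opening of the glycidate at its unsubstituted C-3 leaves the stereocentre of 3 untouched, so the carbinol carbon (later C-3 of ring C) is R.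

Step 3
Reactants: 6 methyl (2R)-3-[2,4-bis(benzyloxy)-6-(methoxymethoxy)phenyl]-2-hydroxypropanoate
Product: 8 (3R)-5,7-bis(benzyloxy)-3-hydroxychroman-2-one, via free phenol ester 7 (not isolated)
Conditions: TsOH·H2O (10 mol %), MeOH, 50 °C; then toluene, 80 °C (MeOH distilled off)
Reagents that add atoms: none
Why: Acid-catalysed acetal exchange removes the MOM group and the freed phenol closes the six-membered aryl lactone (lactonization) without touching the stereocentre.

Step 4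
Reactants: 8 (3R)-5,7-bis(benzyloxy)-3-hydroxychroman-2-one
Product: 9 (3R)-5,7-bis(benzyloxy)chroman-2,3-diol (both C-2 epimers)
Conditions: DIBAL (2.3 equiv), CH2Cl2, −78 °C; aq. potassium sodium tartrate
Reagents that add atoms: none
Why: Partial reduction of a lactone to the lactol by DIBAL at low temperature gives the hemiacetal donor, whose C-2 configuration is irrelevant because C-2 is ionized later.

Step 5
Reactants: 10 5-bromobenzene-1,2,3-triol
Product: 11 1,2,3-tris(benzyloxy)-5-bromobenzene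
Conditions: BnBr (3.5 equiv), K2CO3, DMF, 60 °C, argon
Reagents that add atoms: benzyl bromide, BrCc1ccccc1
Why: Threefold Williamson ether synthesis protects the pyrogallol as benzyl ethers that survive all later steps and leave in step 14.

Step 6
Reactants: 11 1,2,3-tris(benzyloxy)-5-bromobenzene
Product: 12 1,2,3-tris(benzyloxy)-5-bromo-4-iodobenzene
Conditions: NIS (1.05 equiv), TFA (cat.), MeCN, rt, dark
Reagents that add atoms: N-iodosuccinimide, O=C1CCC(=O)N1I
Why: Electrophilic aromatic iodination; the two free positions are equivalent by symmetry and each is ortho and para to benzyloxy groups, so one regioisomer should form.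

Step 7
Reactants: 12 1,2,3-tris(benzyloxy)-5-bromo-4-iodobenzene; 13 [3,4-bis(benzyloxy)phenyl]boronic acid
Product: 14 3',4,4',5,6-pentakis(benzyloxy)-2-bromo-1,1'-biphenyl
Conditions: Pd(PPh3)4 (5 mol %), 2 M aq. Na2CO3, DME, 85 °C
Reagents that add atoms: none
Why: Suzuki–Miyaura coupling; zerovalent palladium inserts into the C–I bond much faster than into the C–Br bond, so the bromine stays as the handle for step 12.

Step 8
Reactants: 14 3',4,4',5,6-pentakis(benzyloxy)-2-bromo-1,1'-biphenyl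
Product: 15 4,4',5,5',6-pentakis(benzyloxy)-2-bromo-2'-iodo-1,1'-biphenyl
Conditions: NIS (1.05 equiv), TFA (cat.), MeCN–CH2Cl2, 0 °C
Reagents that add atoms: N-iodosuccinimide, O=C1CCC(=O)N1I
Why: Electrophilic iodination should go to the catechol-ring carbon para to a benzyloxy group and ortho to the biaryl bond, since the only free carbon of the pyrogallol ring is flanked by Br and OBn.

Step 9
Reactants: 15 4,4',5,5',6-pentakis(benzyloxy)-2-bromo-2'-iodo-1,1'-biphenyl
Product: 18 potassium [2'-bromo-4,4',5,5',6'-pentakis(benzyloxy)biphenyl-2-yl]trifluoroborate, via arylmagnesium chloride 16 (not isolated), via dimethyl arylboronate 17 (not isolated)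
Conditions: i-PrMgCl·LiCl, THF, −20 °C; B(OMe)3, −20 °C to rt; aq. KHF2, MeOH, rt
Reagents that add atoms: trimethyl borate, COB(OC)OC; potassium hydrogen difluoride, [K+].[F-].F
Why: Iodine–magnesium exchange is selective over the aryl bromide, and borylation followed by KHF2 gives a crystallizable trifluoroborate on the catechol ring only.

Step 10
Reactants: 18 potassium [2'-bromo-4,4',5,5',6'-pentakis(benzyloxy)biphenyl-2-yl]trifluoroborate; 9 (3R)-5,7-bis(benzyloxy)chroman-2,3-diol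
Product: 21 (2R,3R)-5,7-bis(benzyloxy)-2-[2'-bromo-4,4',5,5',6'-pentakis(benzyloxy)biphenyl-2-yl]chroman-3-ol, via aryldifluoroborane 19 (not isolated), via borate-tethered chromenylium zwitterion 20 (not isolated)
Conditions: BF3·OEt2 (1.1 equiv), 4 Å MS, CH2Cl2–MeCN, −40 °C; then 9 (1.5 equiv) added slowly, −40 to 0 °C; aq. NaHCO3
Reagents that add atoms: none
Why: Proposed new method: BF3·OEt2 abstracts fluoride from 18 to give borane 19, which binds O-3 of 9 while the hemiacetal hydroxyl leaves, so the borate in 20 sits on one face of the benzopyranyl oxocarbenium ion and a 1,2-shift of its ipso carbon through a five-membered transition state (C-2, C-3, O-3, B, C-ipso) can only place the aryl group cis to O-3, setting C-2 as R from the 3R centre; the closest known reaction types are the Petasis borono-Mannich reaction, its hydroxyl-directed cis-selective addition of boronates to cyclic N-acyliminium ions, and the untethered addition of organotrifluoroborates to acetal-derived oxocarbenium ions.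

Step 11
Reactants: 21 (2R,3R)-5,7-bis(benzyloxy)-2-[2'-bromo-4,4',5,5',6'-pentakis(benzyloxy)biphenyl-2-yl]chroman-3-ol
Product: 22 (2R,3R)-3,5,7-tris(benzyloxy)-2-[2'-bromo-4,4',5,5',6'-pentakis(benzyloxy)biphenyl-2-yl]chromane
Conditions: NaH, BnBr, Bu4NI (cat.), THF–DMF, 0 °C to rt
Reagents that add atoms: benzyl bromide, BrCc1ccccc1
Why: Williamson etherification caps O-3 of the epicatechin unit, so that the organolithium of step 12 is not quenched and the donor hydroxyl is the only tether site in step 13.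

Step 12
Reactants: 22 (2R,3R)-3,5,7-tris(benzyloxy)-2-[2'-bromo-4,4',5,5',6'-pentakis(benzyloxy)biphenyl-2-yl]chromane
Product: 25 potassium {4,4',5,5',6-pentakis(benzyloxy)-2'-[(2R,3R)-3,5,7-tris(benzyloxy)chroman-2-yl]biphenyl-2-yl}trifluoroborate, via aryllithium 23 (not isolated), via dimethyl arylboronate 24 (not isolated)
Conditions: n-BuLi, THF, −78 °C; B(OMe)3, −78 °C to rt; aq. KHF2, MeOH, rt
Reagents that add atoms: trimethyl borate, COB(OC)OC; potassium hydrogen difluoride, [K+].[F-].F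
Why: Bromine–lithium exchange at −78 °C is faster than any deprotonation of the benzyl ethers, and borylation with KHF2 puts boron on exactly the pyrogallol-ring carbon that must bond to C-2.

Step 13
Reactants: 25 potassium {4,4',5,5',6-pentakis(benzyloxy)-2'-[(2R,3R)-3,5,7-tris(benzyloxy)chroman-2-yl]biphenyl-2-yl}trifluoroborate; 9 (3R)-5,7-bis(benzyloxy)chroman-2,3-diol
Product: 28 (2R,3R)-5,7-bis(benzyloxy)-2-{4,4',5,5',6-pentakis(benzyloxy)-2'-[(2R,3R)-3,5,7-tris(benzyloxy)chroman-2-yl]biphenyl-2-yl}chroman-3-ol, via aryldifluoroborane 26 (not isolated), via borate-tethered chromenylium zwitterion 27 (not isolated)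
Conditions: BF3·OEt2 (1.1 equiv), 4 Å MS, CH2Cl2–MeCN, −40 °C; then 9 (2 equiv) added slowly, −40 to 0 °C; aq. NaHCO3
Reagents that add atoms: none
Why: Proposed new method: BF3·OEt2 converts 25 into the Lewis-acidic borane 26, which binds O-3 of donor 9 and whose acidic adduct expels the hemiacetal hydroxyl as water, giving zwitterion 27 in which a tetracoordinate aryl borate is tethered through O-3 to one face of a 5,7-dialkoxybenzopyranyl oxocarbenium ion; a 1,2-shift of the ipso carbon from boron to C-2 then forms the ring B–C-2 bond and hydrolysis frees the 3-OH. The closest known reaction types are the Petasis borono-Mannich reaction (aryl transfer from a borate held by an α-hydroxyl to an iminium carbon), its hydroxyl-directed cis-selective version on cyclic N-acyliminium ions, and the addition of organotrifluoroborates to acetal-derived oxocarbenium ions; the chroman-2,3-diol as oxocarbenium precursor is the untested element. No ring of the target is closed here: ring C of the new unit is already present in 9, and the only cycle involved is the transient five-membered array C-2–C-3–O-3–B–C-ipso of the transition state. The one new stereocentre, C-2, is set R by the 3R centre of 9, because the boron-bound aryl group can reach C-2 only on the face that carries O-3, which gives the 2,3-cis relationship directly. The step needs cis over trans delivery (secured by the tether), bonding at the boron-bearing carbon and not at the electronically richer free CH of the pyrogallol ring (secured because the migrating terminus of a borate is its ipso carbon), and aryl transfer ahead of Friedel–Crafts attack of the cation on C-6 or C-8 of a ring A (favoured by intramolecularity, low temperature and slow addition of 9). The benzyl ether on O-3 of the epicatechin unit leaves the donor hydroxyl as the only site for the tether.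

Step 14
Reactants: 28 (2R,3R)-5,7-bis(benzyloxy)-2-{4,4',5,5',6-pentakis(benzyloxy)-2'-[(2R,3R)-3,5,7-tris(benzyloxy)chroman-2-yl]biphenyl-2-yl}chroman-3-ol
Product: 29 degalloyl theasinensin F
Conditions: H2 (1 atm), Pd(OH)2/C, THF–MeOH, rt; filtration under argon
Reagents that add atoms: none
Why: Hydrogenolysis of all ten benzyl ethers under the mild conditions usual for benzylated flavan-3-ols should free the polyphenol without cleaving the benzylic C-2–O-1 bonds or touching the stereocentres.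

**Compound list**
1 | 3,5-bis(benzyloxy)phenol | Oc1cc(OCc2ccccc2)cc(OCc2ccccc2)c1 | starting material
2 | 1,3-bis(benzyloxy)-5-(methoxymethoxy)benzene | COCOc1cc(OCc2ccccc2)cc(OCc2ccccc2)c1 | intermediate
3 | methyl (2R)-oxirane-2-carboxylate (methyl (R)-glycidate) | COC(=O)[C@H]1CO1 | starting material
4 | [2,4-bis(benzyloxy)-6-(methoxymethoxy)phenyl]lithium | [Li]c1c(OCOC)cc(OCc2ccccc2)cc1OCc1ccccc1 | intermediate
5 | [2,4-bis(benzyloxy)-6-(methoxymethoxy)phenyl]magnesium bromide | Br[Mg]c1c(OCOC)cc(OCc2ccccc2)cc1OCc1ccccc1 | intermediate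
6 | methyl (2R)-3-[2,4-bis(benzyloxy)-6-(methoxymethoxy)phenyl]-2-hydroxypropanoate | COC(=O)[C@H](O)Cc1c(OCOC)cc(OCc2ccccc2)cc1OCc1ccccc1 | intermediate
7 | methyl (2R)-3-[2,4-bis(benzyloxy)-6-hydroxyphenyl]-2-hydroxypropanoate | COC(=O)[C@H](O)Cc1c(O)cc(OCc2ccccc2)cc1OCc1ccccc1 | intermediate
8 | (3R)-5,7-bis(benzyloxy)-3-hydroxychroman-2-one | O=C1Oc2cc(OCc3ccccc3)cc(OCc3ccccc3)c2C[C@H]1O | intermediate
9 | (3R)-5,7-bis(benzyloxy)chroman-2,3-diol | OC1Oc2cc(OCc3ccccc3)cc(OCc3ccccc3)c2C[C@H]1O | intermediate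
10 | 5-bromobenzene-1,2,3-triol | Oc1cc(Br)cc(O)c1O | starting material
11 | 1,2,3-tris(benzyloxy)-5-bromobenzene | Brc1cc(OCc2ccccc2)c(OCc2ccccc2)c(OCc2ccccc2)c1 | intermediate
12 | 1,2,3-tris(benzyloxy)-5-bromo-4-iodobenzene | Brc1cc(OCc2ccccc2)c(OCc2ccccc2)c(OCc2ccccc2)c1I | intermediate
13 | [3,4-bis(benzyloxy)phenyl]boronic acid | OB(O)c1ccc(OCc2ccccc2)c(OCc2ccccc2)c1 | starting material
14 | 3',4,4',5,6-pentakis(benzyloxy)-2-bromo-1,1'-biphenyl | Brc1cc(OCc2ccccc2)c(OCc2ccccc2)c(OCc2ccccc2)c1-c1ccc(OCc2ccccc2)c(OCc2ccccc2)c1 | intermediate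
15 | 4,4',5,5',6-pentakis(benzyloxy)-2-bromo-2'-iodo-1,1'-biphenyl | Brc1cc(OCc2ccccc2)c(OCc2ccccc2)c(OCc2ccccc2)c1-c1cc(OCc2ccccc2)c(OCc2ccccc2)cc1I | intermediate
16 | [2'-bromo-4,4',5,5',6'-pentakis(benzyloxy)biphenyl-2-yl]magnesium chloride | Cl[Mg]c1cc(OCc2ccccc2)c(OCc2ccccc2)cc1-c1c(Br)cc(OCc2ccccc2)c(OCc2ccccc2)c1OCc1ccccc1 | intermediate
17 | dimethyl [2'-bromo-4,4',5,5',6'-pentakis(benzyloxy)biphenyl-2-yl]boronate | COB(OC)c1cc(OCc2ccccc2)c(OCc2ccccc2)cc1-c1c(Br)cc(OCc2ccccc2)c(OCc2ccccc2)c1OCc1ccccc1 | intermediate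
18 | potassium [2'-bromo-4,4',5,5',6'-pentakis(benzyloxy)biphenyl-2-yl]trifluoroborate | [K+].F[B-](F)(F)c1cc(OCc2ccccc2)c(OCc2ccccc2)cc1-c1c(Br)cc(OCc2ccccc2)c(OCc2ccccc2)c1OCc1ccccc1 | intermediate
19 | [2'-bromo-4,4',5,5',6'-pentakis(benzyloxy)biphenyl-2-yl]difluoroborane | FB(F)c1cc(OCc2ccccc2)c(OCc2ccccc2)cc1-c1c(Br)cc(OCc2ccccc2)c(OCc2ccccc2)c1OCc1ccccc1 | intermediate
20 | (3R)-5,7-bis(benzyloxy)-3-{[aryl(difluoro)boranuidyl]oxy}-3,4-dihydrochromenylium inner salt (aryl as in 19) | F[B-](F)(O[C@@H]1Cc2c(OCc3ccccc3)cc(OCc3ccccc3)cc2[O+]=C1)c1cc(OCc2ccccc2)c(OCc2ccccc2)cc1-c1c(Br)cc(OCc2ccccc2)c(OCc2ccccc2)c1OCc1ccccc1 | intermediate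
21 | (2R,3R)-5,7-bis(benzyloxy)-2-[2'-bromo-4,4',5,5',6'-pentakis(benzyloxy)biphenyl-2-yl]chroman-3-ol | c5ccccc5COc1cc(OCc5ccccc5)c2c(c1)O[C@H](c1cc(OCc5ccccc5)c(OCc5ccccc5)cc1-c1c(Br)cc(OCc5ccccc5)c(OCc5ccccc5)c1OCc5ccccc5)[C@H](O)C2 | intermediate
22 | (2R,3R)-3,5,7-tris(benzyloxy)-2-[2'-bromo-4,4',5,5',6'-pentakis(benzyloxy)biphenyl-2-yl]chromane | c5ccccc5COc1cc(OCc5ccccc5)c2c(c1)O[C@H](c1cc(OCc5ccccc5)c(OCc5ccccc5)cc1-c1c(Br)cc(OCc5ccccc5)c(OCc5ccccc5)c1OCc5ccccc5)[C@H](OCc5ccccc5)C2 | intermediate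
23 | {4,4',5,5',6-pentakis(benzyloxy)-2'-[(2R,3R)-3,5,7-tris(benzyloxy)chroman-2-yl]biphenyl-2-yl}lithium | c5ccccc5COc1cc(OCc5ccccc5)c2c(c1)O[C@H](c1cc(OCc5ccccc5)c(OCc5ccccc5)cc1-c1c([Li])cc(OCc5ccccc5)c(OCc5ccccc5)c1OCc5ccccc5)[C@H](OCc5ccccc5)C2 | intermediate
24 | dimethyl {4,4',5,5',6-pentakis(benzyloxy)-2'-[(2R,3R)-3,5,7-tris(benzyloxy)chroman-2-yl]biphenyl-2-yl}boronate | c5ccccc5COc1cc(OCc5ccccc5)c2c(c1)O[C@H](c1cc(OCc5ccccc5)c(OCc5ccccc5)cc1-c1c(B(OC)OC)cc(OCc5ccccc5)c(OCc5ccccc5)c1OCc5ccccc5)[C@H](OCc5ccccc5)C2 | intermediate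
25 | potassium {4,4',5,5',6-pentakis(benzyloxy)-2'-[(2R,3R)-3,5,7-tris(benzyloxy)chroman-2-yl]biphenyl-2-yl}trifluoroborate | [K+].c5ccccc5COc1cc(OCc5ccccc5)c2c(c1)O[C@H](c1cc(OCc5ccccc5)c(OCc5ccccc5)cc1-c1c([B-](F)(F)F)cc(OCc5ccccc5)c(OCc5ccccc5)c1OCc5ccccc5)[C@H](OCc5ccccc5)C2 | intermediate
26 | {4,4',5,5',6-pentakis(benzyloxy)-2'-[(2R,3R)-3,5,7-tris(benzyloxy)chroman-2-yl]biphenyl-2-yl}difluoroborane | c5ccccc5COc1cc(OCc5ccccc5)c2c(c1)O[C@H](c1cc(OCc5ccccc5)c(OCc5ccccc5)cc1-c1c(B(F)F)cc(OCc5ccccc5)c(OCc5ccccc5)c1OCc5ccccc5)[C@H](OCc5ccccc5)C2 | intermediate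
27 | (3R)-5,7-bis(benzyloxy)-3-{[aryl(difluoro)boranuidyl]oxy}-3,4-dihydrochromenylium inner salt (aryl as in 26) | c5ccccc5COc1cc(OCc5ccccc5)c2c(c1)O[C@H](c1cc(OCc5ccccc5)c(OCc5ccccc5)cc1-c1c([B-](F)(F)O[C@@H]3Cc4c(OCc5ccccc5)cc(OCc5ccccc5)cc4[O+]=C3)cc(OCc5ccccc5)c(OCc5ccccc5)c1OCc5ccccc5)[C@H](OCc5ccccc5)C2 | intermediate
28 | (2R,3R)-5,7-bis(benzyloxy)-2-{4,4',5,5',6-pentakis(benzyloxy)-2'-[(2R,3R)-3,5,7-tris(benzyloxy)chroman-2-yl]biphenyl-2-yl}chroman-3-ol | c5ccccc5COc1cc(OCc5ccccc5)c2c(c1)O[C@H](c1cc(OCc5ccccc5)c(OCc5ccccc5)cc1-c1c([C@H]3Oc4cc(OCc5ccccc5)cc(OCc5ccccc5)c4C[C@H]3O)cc(OCc5ccccc5)c(OCc5ccccc5)c1OCc5ccccc5)[C@H](OCc5ccccc5)C2 | intermediate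
29 | degalloyl theasinensin F | Oc1cc(O)c2c(c1)O[C@H](c1cc(O)c(O)cc1-c1c([C@H]3Oc4cc(O)cc(O)c4C[C@H]3O)cc(O)c(O)c1O)[C@H](O)C2 | target

Total steps: 14. Longest linear sequence: 10 steps (steps 5 to 14, from 10).

**Steps most likely to fail**

Step 13 (Proposed new method). What may go wrong:
- capture of the oxocarbenium ion by ring A carbons of 9 or 25 (Friedel–Crafts oligomerization) before the tethered aryl shift;
- loss of H-3 from the cation to an enol, which erases C-3;
- protodeboronation of 26;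
- aryl delivery from a borate that is not bound to O-3, which loses facial control.

The fallback uses known reaction types, sets out from 8 and 22 and returns at 29.
- Lactone 8 is benzylated under acid (benzyl 2,2,2-trichloroacetimidate, TfOH cat.) to (3R)-3,5,7-tris(benzyloxy)chroman-2-one F1.
- Bromide 22 is converted into aryllithium 23 (n-BuLi, −78 °C) and added to F1; the aryl lactone opens to the hydroxyaryl ketone (2R)-2-(benzyloxy)-3-[2,4-bis(benzyloxy)-6-hydroxyphenyl]-1-{4,4',5,5',6-pentakis(benzyloxy)-2'-[(2R,3R)-3,5,7-tris(benzyloxy)chroman-2-yl]biphenyl-2-yl}propan-1-one F2.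
- Chelation-controlled reduction of the α-benzyloxy ketone (Zn(BH4)2, Et2O) should give the anti alcohol, the (1S,2R)-propan-1-ol F3.
- An intramolecular Mitsunobu etherification (PPh3, DIAD) closes ring C with inversion at the benzylic carbon to the 2,3-cis product, the fully benzylated (2R,3R)-3,5,7-tris(benzyloxy)-2-{4,4',5,5',6-pentakis(benzyloxy)-2'-[(2R,3R)-3,5,7-tris(benzyloxy)chroman-2-yl]biphenyl-2-yl}chromane F4.
- The conditions of step 14 convert F4 into 29.

Step 10 (Proposed new method). The same processes may intervene on the simpler aryl group: untethered cation capture, enolization of the cation, protodeboronation of 19. The fallback sets out from 15 and F1 and returns at 22, bypassing steps 9 to 11.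
- Iodide 15 is converted into Grignard reagent 16 as in step 9 and added to F1 at −78 °C to give (2R)-2-(benzyloxy)-3-[2,4-bis(benzyloxy)-6-hydroxyphenyl]-1-[2'-bromo-4,4',5,5',6'-pentakis(benzyloxy)biphenyl-2-yl]propan-1-one F5.
- Zn(BH4)2 reduction under chelation control should give the anti alcohol, the (1S,2R)-propan-1-ol F6.
- Mitsunobu cyclization with inversion gives 22 directly.

Step 8. Iodination may be poorly regioselective between the two electron-rich rings, or may over-iodinate. The fallback puts boron in place before the biaryl is made; it sets out from 12 and returns at 18.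
- Commercial 1,2-bis(benzyloxy)benzene is dibrominated (Br2, CH2Cl2) to 1,2-bis(benzyloxy)-4,5-dibromobenzene F7.
- Double Miyaura borylation (B2pin2, Pd(dppf)Cl2, KOAc, dioxane) gives 2,2'-[4,5-bis(benzyloxy)-1,2-phenylene]bis(4,4,5,5-tetramethyl-1,3,2-dioxaborolane) F8.
- A single Suzuki–Miyaura coupling of excess F8 with 12 at the C–I bond (Pd(PPh3)4, K3PO4) gives 2-[2'-bromo-4,4',5,5',6'-pentakis(benzyloxy)biphenyl-2-yl]-4,4,5,5-tetramethyl-1,3,2-dioxaborolane F9.
- Aqueous KHF2 converts F9 into 18.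

**Further compounds**
F1 | step 13 | (3R)-3,5,7-tris(benzyloxy)chroman-2-one | O=C1Oc2cc(OCc3ccccc3)cc(OCc3ccccc3)c2C[C@H]1OCc1ccccc1
F2 | step 13 | (2R)-2-(benzyloxy)-3-[2,4-bis(benzyloxy)-6-hydroxyphenyl]-1-{4,4',5,5',6-pentakis(benzyloxy)-2'-[(2R,3R)-3,5,7-tris(benzyloxy)chroman-2-yl]biphenyl-2-yl}propan-1-one | c5ccccc5COc1cc(OCc5ccccc5)c2c(c1)O[C@H](c1cc(OCc5ccccc5)c(OCc5ccccc5)cc1-c1c(C(=O)[C@H](OCc5ccccc5)Cc3c(O)cc(OCc5ccccc5)cc3OCc5ccccc5)cc(OCc5ccccc5)c(OCc5ccccc5)c1OCc5ccccc5)[C@H](OCc5ccccc5)C2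
F3 | step 13 | (1S,2R)-2-(benzyloxy)-3-[2,4-bis(benzyloxy)-6-hydroxyphenyl]-1-{4,4',5,5',6-pentakis(benzyloxy)-2'-[(2R,3R)-3,5,7-tris(benzyloxy)chroman-2-yl]biphenyl-2-yl}propan-1-ol | c5ccccc5COc1cc(OCc5ccccc5)c2c(c1)O[C@H](c1cc(OCc5ccccc5)c(OCc5ccccc5)cc1-c1c([C@H](O)[C@H](OCc5ccccc5)Cc3c(O)cc(OCc5ccccc5)cc3OCc5ccccc5)cc(OCc5ccccc5)c(OCc5ccccc5)c1OCc5ccccc5)[C@H](OCc5ccccc5)C2
F4 | step 13 | (2R,3R)-3,5,7-tris(benzyloxy)-2-{4,4',5,5',6-pentakis(benzyloxy)-2'-[(2R,3R)-3,5,7-tris(benzyloxy)chroman-2-yl]biphenyl-2-yl}chromane | c5ccccc5COc1cc(OCc5ccccc5)c2c(c1)O[C@H](c1cc(OCc5ccccc5)c(OCc5ccccc5)cc1-c1c([C@H]3Oc4cc(OCc5ccccc5)cc(OCc5ccccc5)c4C[C@H]3OCc5ccccc5)cc(OCc5ccccc5)c(OCc5ccccc5)c1OCc5ccccc5)[C@H](OCc5ccccc5)C2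
F5 | step 10 | (2R)-2-(benzyloxy)-3-[2,4-bis(benzyloxy)-6-hydroxyphenyl]-1-[2'-bromo-4,4',5,5',6'-pentakis(benzyloxy)biphenyl-2-yl]propan-1-one | O=C(c1cc(OCc2ccccc2)c(OCc2ccccc2)cc1-c1c(Br)cc(OCc2ccccc2)c(OCc2ccccc2)c1OCc1ccccc1)[C@H](OCc1ccccc1)Cc1c(O)cc(OCc2ccccc2)cc1OCc1ccccc1
F6 | step 10 | (1S,2R)-2-(benzyloxy)-3-[2,4-bis(benzyloxy)-6-hydroxyphenyl]-1-[2'-bromo-4,4',5,5',6'-pentakis(benzyloxy)biphenyl-2-yl]propan-1-ol | O[C@@H](c1cc(OCc2ccccc2)c(OCc2ccccc2)cc1-c1c(Br)cc(OCc2ccccc2)c(OCc2ccccc2)c1OCc1ccccc1)[C@H](OCc1ccccc1)Cc1c(O)cc(OCc2ccccc2)cc1OCc1ccccc1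
F7 | step 8 | 1,2-bis(benzyloxy)-4,5-dibromobenzene | Brc1cc(OCc2ccccc2)c(OCc2ccccc2)cc1Br
F8 | step 8 | 2,2'-[4,5-bis(benzyloxy)-1,2-phenylene]bis(4,4,5,5-tetramethyl-1,3,2-dioxaborolane) | CC1(C)OB(OC1(C)C)c1cc(OCc2ccccc2)c(OCc2ccccc2)cc1B1OC(C)(C)C(C)(C)O1
F9 | step 8 | 2-[2'-bromo-4,4',5,5',6'-pentakis(benzyloxy)biphenyl-2-yl]-4,4,5,5-tetramethyl-1,3,2-dioxaborolane | CC1(C)OB(OC1(C)C)c1cc(OCc2ccccc2)c(OCc2ccccc2)cc1-c1c(Br)cc(OCc2ccccc2)c(OCc2ccccc2)c1OCc1ccccc1
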